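**Plan** (germacrane numbering: C1 ketone, C2=C3–O–C10 furanone, C4=C5, C6–O–C12 lactone on C7/C11(=C13), C8 methacrylate, C9 acetate)
Cuts, in order: lactone acyl bond C12–O6; C5–C6; the O8 and O9 esters; furanone bond O–C3 and bond C1–C2 (back to a C1–O8 γ-lactone and an iodo-enyne C2–C5); C11=C13; the C9/C10 diol; C7–C8.
Enabling feature: C5 is the terminus of a Z-alkenyl arm fixed on C3 of the planar furanone ring (O, C3, C2, C1, C10) and C6 is a carbinol carbon beside C7, so one alkenylchromium-to-aldehyde addition closes the ten-membered carbocycle C1–C10 (nine-membered through the ring oxygen), sets C6 and delivers the hydroxyl for the lactone.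
Forward: C7–C8 bond by vinylogous Mukaiyama–Michael addition, then the C1–O8 lactone diol, the acrylate, acetylide addition and furanone ring, the two esters, the ten-membered ring, and last the α-methylene lactone ring.
Stereochemistry: C7 and C8 from the imidazolidinone catalyst, C9 and C10 from OsO4 anti to the C7 branch, 4Z from anti-carbomagnesiation of propargyl alcohol, C6 from C7 during ring closure.

Key step: step 17

Remark: the hemiketal carbon formed in the acetylide addition and the C11 centre of the transient Mannich base are stereochemically undefined and are written without descriptor; both become sp2 carbons later.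

Step 1
Reactants: 1 3-methylfuran-2(5H)-one
Product: 2 3-methyl-2-(trimethylsilyloxy)furan
Conditions: TMSOTf, Et3N, Et2O, 0 °C
Reagents that add atoms: trimethylsilyl triflate, C[Si](C)(C)OS(=O)(=O)C(F)(F)F
Why: Silyl dienol ether formation, in which soft enolisation of the butenolide and O-silylation should give the aromatic 2-silyloxyfuran needed as the vinylogous nucleophile.

Step 2
Reactants: 2 3-methyl-2-(trimethylsilyloxy)furan; 3 (E)-4,4-dimethoxybut-2-enal
Product: 4 (3R)-4,4-dimethoxy-3-[(2R)-4-methyl-5-oxo-2,5-dihydrofuran-2-yl]butanal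
Conditions: (2S,5S)-5-benzyl-2-tert-butyl-3-methylimidazolidin-4-one (20 mol %), 2,4-dinitrobenzoic acid (20 mol %), H2O (2 equiv), CH2Cl2, −70 °C
Reagents that add atoms: none
Why: Iminium-catalysed vinylogous Mukaiyama–Michael addition, in which the benzyl group of the catalyst shields one face of the (E)-iminium of 3 so that C5 of the furan should add to the open face of C7 (catalyst control), and the open transition state should give the syn relation between the ring oxygen on C8 and the acetal carbon C6 (simple diastereoselection), water taking up the silyl group.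

Step 3
Reactants: 4 butenolide aldehyde
Product: 5 (3R)-4,4-dimethoxy-3-[(2R)-4-methyl-5-oxo-2,5-dihydrofuran-2-yl]butanoic acid
Conditions: NaClO2, NaH2PO4, 2-methylbut-2-ene, tBuOH/H2O, 0 °C
Reagents that add atoms: sodium chlorite, [Na+].[O-]Cl=O
Why: Pinnick oxidation, whose buffered conditions should leave the dimethyl acetal, the butenolide and its base-sensitive γ-centre C8 untouched.

Step 4
Reactants: 5 butenolide acid
Product: 6 tert-butyl (3R)-4,4-dimethoxy-3-[(2R)-4-methyl-5-oxo-2,5-dihydrofuran-2-yl]butanoate
Conditions: O-tert-butyl-N,N'-diisopropylisourea, CH2Cl2, rt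
Reagents that add atoms: O-tert-butyl-N,N'-diisopropylisourea, CC(C)NC(=NC(C)C)OC(C)(C)C
Why: Isourea esterification under neutral conditions, giving a tert-butyl ester that should resist the acetylide of step 11 and is released by acid in step 18.

Step 5
Reactants: 6 butenolide tert-butyl ester
Product: 7 tert-butyl (3R)-3-[(2S,3S,4S)-3,4-dihydroxy-4-methyl-5-oxooxolan-2-yl]-4,4-dimethoxybutanoate
Conditions: OsO4 (5 mol %), NMO, acetone/H2O, rt
Reagents that add atoms: N-methylmorpholine N-oxide, C[N+]1([O-])CCOCC1; water, O (both oxygens pass through the catalytic OsO4)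
Why: Catalytic syn-dihydroxylation, in which OsO4 should add to the C9=C10 bond of the butenolide on the ring face anti to the C7 branch at C8, setting C9 and C10 as the cis-diol trans to C7.

Step 6
Reactants: 7 lactone diol
Product: 8 lactone with O9 as TBS ether and O10 as TMS ether
Conditions: TBSOTf (1.05 equiv), 2,6-lutidine, CH2Cl2, −78 °C; then TMSOTf, −78 to −40 °C
Reagents that add atoms: tert-butyldimethylsilyl triflate, CC(C)(C)[Si](C)(C)OS(=O)(=O)C(F)(F)F; trimethylsilyl triflate, C[Si](C)(C)OS(=O)(=O)C(F)(F)F
Why: Silyl ether formation with steric differentiation, in which the bulky triflate should react only with the secondary C9 hydroxyl at low temperature and the small one then caps the tertiary C10 hydroxyl, so that no O–H remains for steps 7 and 11.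

Step 7
Reactants: 8 bis-silylated lactone ester
Product: 11 tert-butyl acrylate lactone (C11=C13 installed), via Mannich base 9 (not isolated), via trimethylammonium iodide 10 (not isolated)
Conditions: LiN(iPr)2, THF, −78 °C; CH2=NMe2+ I−, −78 °C to rt; MeI, CH2Cl2, rt; DBU, rt
Reagents that add atoms: N,N-dimethylmethyleneiminium iodide (Eschenmoser's salt), C=[N+](C)C.[I-]
Why: α-Methylenation of an ester by enolate Mannich reaction, N-methylation and Hofmann-type elimination, which should be site-selective because C11 carries the only acidic hydrogens (the lactone α-carbon C10 is fully substituted).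

Step 8
Reactants: 12 prop-2-yn-1-ol
Product: 13 (Z)-3-iodo-2-methylprop-2-en-1-ol
Conditions: MeMgBr (2.5 equiv), CuI (10 mol %), THF, −10 °C to rt; then I2, −10 °C
Reagents that add atoms: methylmagnesium bromide, C[Mg]Br; iodine, II
Why: Copper-catalysed anti-carbomagnesiation of the propargylic alkoxide, in which magnesium ends cis to the CH2O group in a five-membered chelate and iodinolysis with retention should give the Z iodide that fixes the later 4Z geometry.

Step 9
Reactants: 13 (Z)-3-iodo-2-methylprop-2-en-1-ol
Product: 14 (Z)-3-iodo-2-methylprop-2-enal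
Conditions: MnO2, CH2Cl2, rt, dark
Reagents that add atoms: none
Why: Allylic alcohol oxidation on MnO2 under neutral conditions, which should keep the Z geometry of the β-iodoenal.

Step 10
Reactants: 14 (Z)-3-iodo-2-methylprop-2-enal
Product: 15 (Z)-1-iodo-2-methylbut-1-en-3-yne
Conditions: dimethyl (1-diazo-2-oxopropyl)phosphonate, K2CO3, MeOH, 0 °C; used as a solution
Reagents that add atoms: dimethyl (1-diazo-2-oxopropyl)phosphonate, CC(=O)C(=[N+]=[N-])P(=O)(OC)OC
Why: Seyferth–Gilbert homologation in the Ohira–Bestmann variant, which should convert the aldehyde into the terminal alkyne through an alkylidene carbene without touching the alkenyl iodide.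

Step 11
Reactants: 11 tert-butyl acrylate lactone; 15 (Z)-1-iodo-2-methylbut-1-en-3-yne
Product: 16 alkynyl lactol (C1 hemiketal bearing the C2≡C3–C4(Me)=C5HI arm)
Conditions: 15 (1.5 equiv), LiN(SiMe3)2 (1.4 equiv), THF, −78 °C; then 11, −78 to −50 °C; aq NH4Cl
Reagents that add atoms: none
Why: Acetylide addition to a lactone, in which the lithium acetylide should add once to the α-oxygenated carbonyl C1 to give a lactolate stable at low temperature, while the hindered conjugated tert-butyl ester and the alkenyl iodide (no halogen–metal exchange with an amide base) are left alone.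

Step 12
Reactants: 16 alkynyl lactol
Product: 18 furanone alcohol (free O8–H), via desilylated lactol 17 (not isolated)
Conditions: PPTS (cat.), MeOH, 0 °C; evaporate; Ph3PAuNTf2 (5 mol %), toluene, rt
Reagents that add atoms: none
Why: Methanolysis of the tertiary TMS ether followed by gold-catalysed 5-endo-dig hydroalkoxylation, in which the C10 hydroxyl should add to C3 of the alkyne activated by monovalent gold, the hemiketal then collapses to the C1 ketone of the 3(2H)-furanone and releases O8–H, and the TBS ether on O9 blocks the competing 6-endo closure.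

Step 13
Reactants: 18 furanone alcohol
Product: 19 O8 methacrylate
Conditions: methacrylic anhydride, Et3N, DMAP (cat.), CH2Cl2, 0 °C to rt
Reagents that add atoms: methacrylic anhydride, CC(=C)C(=O)OC(=O)C(C)=C
Why: DMAP-catalysed acylation of the only free hydroxyl, the alternative closure of O8 onto C13 being a disfavoured 5-endo-trig process.

Step 14
Reactants: 19 O8 methacrylate
Product: 20 C9 alcohol
Conditions: HF·pyridine, pyridine, THF, 0 °C to rt
Reagents that add atoms: none
Why: Fluoride-mediated silyl ether cleavage under buffered acidic conditions, which should avoid O8-to-O9 acyl migration and keep the dimethyl acetal.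

Step 15
Reactants: 20 C9 alcohol
Product: 21 O9 acetate
Conditions: Ac2O, DMAP, pyridine, CH2Cl2, rt
Reagents that add atoms: acetic anhydride, CC(=O)OC(C)=O
Why: DMAP-catalysed acetylation of the hindered secondary hydroxyl, placed before the aldehyde is unveiled so that O9 cannot form a five-membered lactol with C6.

Step 16
Reactants: 21 O9 acetate
Product: 22 C6 aldehyde
Conditions: LiBF4, MeCN/H2O (98:2), rt; used at once
Reagents that add atoms: water, O
Why: Lewis acid-assisted acetal hydrolysis under nearly neutral conditions, chosen because the β-acyloxy β,γ-unsaturated aldehyde could eliminate the C8 ester, epimerise at C7 or move the C11=C13 bond into conjugation under base or strong acid.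

Step 17
Reactants: 22 C6 aldehyde with (Z)-alkenyl iodide at C5
Product: 23 ten-membered (6R)-allylic alcohol, tert-butyl ester
Conditions: CrCl2 (10 equiv), NiCl2 (10 mol %), DMSO/THF, rt, slow addition to a final 2 mM
Reagents that add atoms: none
Why: NiCl2 is reduced by CrCl2 to zerovalent nickel, which inserts into the C5–I bond, transmetalation to trivalent chromium gives the (Z)-alkenylchromium species with retention, and this adds 1,2 to the chromium-activated C6 aldehyde to form C5–C6. The closest known reaction type is the intramolecular Nozaki–Hiyama–Kishi alkenylation used to close medium rings and macrocycles. One σ-bond closes two rings at once, the ten-membered carbocycle C1–C10 (10-exo-trig at the carbonyl) and the nine-membered oxacycle through the furanone oxygen (9-exo-trig), which is possible because the planar furanone holds the C3 alkenyl arm and the C10 chain on one edge and the Z geometry turns C5 back toward C6. The new stereocentre C6 is controlled by C7 under ring constraint: in the Felkin–Anh arrangement open to the forming ring, the C7–C8 ring bond lies anti to the incoming C5 and H7 flanks the trajectory, which should give the 6R alcohol with H6 and H7 trans. The step needs chemoselectivity for the aldehyde over three esters and the furanone ketone, secured by the low basicity and aldehyde selectivity of the alkenylchromium reagent, and it needs ring closure to outrun oligomerisation, secured by the preorganising furanone and slow addition at high dilution. No base is present, so the β-acyloxy aldehyde should not eliminate and C7 should keep its configuration.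

Step 18
Reactants: 23 ten-membered (6R)-allylic alcohol, tert-butyl ester
Product: 24 target, (4Z,6R,7S,8S,9S,10S)-9-acetoxy-8-methacryloyloxy-1-oxo-3,10-epoxygermacra-2,4,11(13)-trien-12,6-olide
Conditions: TFA, CH2Cl2, 0 °C to rt
Reagents that add atoms: none
Why: Acidolysis of the tert-butyl ester and acid-catalysed γ-lactonisation (5-exo-trig acyl substitution at C12), which should form the O6–C12 bond with retention at C6 because ionisation at C6 would give an allyl cation conjugated to the electron-poor furanone.

**Compound list**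
1 | 3-methylfuran-2(5H)-one | CC1=CCOC1=O | starting material
2 | 3-methyl-2-(trimethylsilyloxy)furan | Cc1ccoc1O[Si](C)(C)C | intermediate
3 | (E)-4,4-dimethoxybut-2-enal | COC(OC)/C=C/C=O | starting material
4 | (3R)-4,4-dimethoxy-3-[(2R)-4-methyl-5-oxo-2,5-dihydrofuran-2-yl]butanal | O=CC[C@@H](C(OC)OC)[C@@H]1OC(=O)C(C)=C1 | intermediate
5 | (3R)-4,4-dimethoxy-3-[(2R)-4-methyl-5-oxo-2,5-dihydrofuran-2-yl]butanoic acid | OC(=O)C[C@@H](C(OC)OC)[C@@H]1OC(=O)C(C)=C1 | intermediate
6 | tert-butyl (3R)-4,4-dimethoxy-3-[(2R)-4-methyl-5-oxo-2,5-dihydrofuran-2-yl]butanoate | CC(C)(C)OC(=O)C[C@@H](C(OC)OC)[C@@H]1OC(=O)C(C)=C1 | intermediate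
7 | tert-butyl (3R)-3-[(2S,3S,4S)-3,4-dihydroxy-4-methyl-5-oxooxolan-2-yl]-4,4-dimethoxybutanoate | CC(C)(C)OC(=O)C[C@@H](C(OC)OC)[C@@H]1OC(=O)[C@@](C)(O)[C@H]1O | intermediate
8 | tert-butyl (3R)-3-[(2S,3S,4S)-3-(tert-butyldimethylsilyloxy)-4-methyl-5-oxo-4-(trimethylsilyloxy)oxolan-2-yl]-4,4-dimethoxybutanoate | CC(C)(C)OC(=O)C[C@@H](C(OC)OC)[C@@H]1OC(=O)[C@@](C)(O[Si](C)(C)C)[C@H]1O[Si](C)(C)C(C)(C)C | intermediate
9 | Mannich base, 8 with a dimethylaminomethyl group on C11 (not isolated) | CC(C)(C)OC(=O)C(CN(C)C)[C@@H](C(OC)OC)[C@@H]1OC(=O)[C@@](C)(O[Si](C)(C)C)[C@H]1O[Si](C)(C)C(C)(C)C | intermediate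
10 | trimethylammonium iodide of 9 (not isolated) | CC(C)(C)OC(=O)C(C[N+](C)(C)C)[C@@H](C(OC)OC)[C@@H]1OC(=O)[C@@](C)(O[Si](C)(C)C)[C@H]1O[Si](C)(C)C(C)(C)C.[I-] | intermediate
11 | tert-butyl (3R)-3-[(2S,3S,4S)-3-(tert-butyldimethylsilyloxy)-4-methyl-5-oxo-4-(trimethylsilyloxy)oxolan-2-yl]-4,4-dimethoxy-2-methylidenebutanoate | CC(C)(C)OC(=O)C(=C)[C@@H](C(OC)OC)[C@@H]1OC(=O)[C@@](C)(O[Si](C)(C)C)[C@H]1O[Si](C)(C)C(C)(C)C | intermediate
12 | prop-2-yn-1-ol | C#CCO | starting material
13 | (Z)-3-iodo-2-methylprop-2-en-1-ol | OC/C(C)=C\I | intermediate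
14 | (Z)-3-iodo-2-methylprop-2-enal | O=C/C(C)=C\I | intermediate
15 | (Z)-1-iodo-2-methylbut-1-en-3-yne | C#C/C(C)=C\I | intermediate
16 | alkynyl lactol: 11 with the lactone carbonyl C1 turned into a hemiketal carrying the (Z)-4-iodo-3-methylbut-3-en-1-ynyl group (anomeric mixture; O9 TBS, O10 TMS) | CC(C)(C)OC(=O)C(=C)[C@@H](C(OC)OC)[C@@H]1OC(O)(C#C/C(C)=C\I)[C@@](C)(O[Si](C)(C)C)[C@H]1O[Si](C)(C)C(C)(C)C | intermediate
17 | 16 with free C10 hydroxyl (not isolated) | CC(C)(C)OC(=O)C(=C)[C@@H](C(OC)OC)[C@@H]1OC(O)(C#C/C(C)=C\I)[C@@](C)(O)[C@H]1O[Si](C)(C)C(C)(C)C | intermediate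
18 | furanone alcohol: (2S)-2-methyl-5-[(Z)-1-iodoprop-1-en-2-yl]furan-3(2H)-one whose C2 (= C10) carries the chain C9H(OTBS)–C8H(OH)–C7H[CH(OMe)2]–C(=CH2)CO2tBu, C7 to C9 configured as in 11 | CC(C)(C)OC(=O)C(=C)[C@@H](C(OC)OC)[C@H](O)[C@H](O[Si](C)(C)C(C)(C)C)[C@]1(C)OC(/C(C)=C\I)=CC1=O | intermediate
19 | 18 with O8 as methacrylate | CC(C)(C)OC(=O)C(=C)[C@@H](C(OC)OC)[C@H](OC(=O)C(C)=C)[C@H](O[Si](C)(C)C(C)(C)C)[C@]1(C)OC(/C(C)=C\I)=CC1=O | intermediate
20 | 19 with free C9 hydroxyl | CC(C)(C)OC(=O)C(=C)[C@@H](C(OC)OC)[C@H](OC(=O)C(C)=C)[C@H](O)[C@]1(C)OC(/C(C)=C\I)=CC1=O | intermediate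
21 | 20 with O9 as acetate | CC(C)(C)OC(=O)C(=C)[C@@H](C(OC)OC)[C@H](OC(=O)C(C)=C)[C@H](OC(C)=O)[C@]1(C)OC(/C(C)=C\I)=CC1=O | intermediate
22 | 21 with C6 as free aldehyde | CC(C)(C)OC(=O)C(=C)[C@@H](C=O)[C@H](OC(=O)C(C)=C)[C@H](OC(C)=O)[C@]1(C)OC(/C(C)=C\I)=CC1=O | intermediate
23 | tert-butyl ester of the (4Z,6R,7S,8S,9S,10S)-9-acetoxy-6-hydroxy-8-methacryloyloxy-1-oxo-3,10-epoxygermacra-2,4,11(13)-trien-12-oic acid | CC(C)(C)OC(=O)C(=C)[C@H]1[C@H](O)/C=C(/C)C2=CC(=O)[C@@](C)(O2)[C@@H](OC(C)=O)[C@H]1OC(=O)C(C)=C | intermediate
24 | (4Z,6R,7S,8S,9S,10S)-9-acetoxy-8-methacryloyloxy-1-oxo-3,10-epoxygermacra-2,4,11(13)-trien-12,6-olide | C=C(C)C(=O)O[C@H]1[C@H]2C(=C)C(=O)O[C@@H]2/C=C(/C)C2=CC(=O)[C@@](C)(O2)[C@H]1OC(C)=O | target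

**Step count and risks**
Total steps: 18. Longest linear sequence: 15 (steps 1–7 and 11–18).

Steps most likely to fail:

1. Step 17. What may go wrong: attack of C5 on the wrong face of the aldehyde, so that the C6 epimer forms, with oligomerisation or protodeiodination as further losses. The fallback sets out from 22: the ring closure is run as in step 17, and the C6-epimeric alcohol F1 is inverted by a Mitsunobu reaction with formic acid (PPh3, DIAD, HCO2H, THF, 0 °C) to the 6R formate F2. The formyl group of F2 is then removed selectively with NaHCO3 in MeOH at 0 °C, which leaves the acetate and methacrylate and comes back to the route at 23.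

2. Step 2. What may go wrong: poor or reversed simple diastereoselection (syn against anti) in the open transition state with the acetal-bearing enal, while the catalyst still controls C7. The fallback sets out from 2 and 3: the adduct mixture is accepted, and the C8-epimeric aldehyde F3 is carried together with 4 through steps 3 and 4 as the C8-epimeric acid F4 and the C8-epimeric ester F5. F5 is separated from 6 by chromatography and re-equilibrated at the acidic butenolide γ-carbon C8 (DBU cat., CH2Cl2, rt, through the 2-oxidofuran). The resulting mixture is separated again and recycled, so that the material comes back to the route at 6.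

3. Step 11. What may go wrong: slow addition at the lactone carbonyl, which is flanked by the fully substituted C10, allowing attack at the acrylate ester or double addition. The fallback sets out from 11: the lactone is reduced with iBu2AlH (toluene, −78 °C) to the lactol F6, whose open aldehyde form takes up the lithium acetylide of 15 (3 equiv, THF, −78 to 0 °C) to give the propargylic diol F7. The propargylic hydroxyl of F7 is oxidised selectively with MnO2 (CH2Cl2, rt), and the ynone closes onto O8 to give the lactol 16, where the route resumes.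

**Further compounds**
F1 | step 17 | C6 epimer (6S) of alcohol 23 | CC(C)(C)OC(=O)C(=C)[C@H]1[C@@H](O)/C=C(/C)C2=CC(=O)[C@@](C)(O2)[C@@H](OC(C)=O)[C@H]1OC(=O)C(C)=C
F2 | step 17 | O6 formate of 23 (6R) | CC(C)(C)OC(=O)C(=C)[C@H]1[C@H](OC=O)/C=C(/C)C2=CC(=O)[C@@](C)(O2)[C@@H](OC(C)=O)[C@H]1OC(=O)C(C)=C
F3 | step 2 | C8 epimer of aldehyde 4 | O=CC[C@@H](C(OC)OC)[C@H]1OC(=O)C(C)=C1
F4 | step 2 | C8 epimer of acid 5 | OC(=O)C[C@@H](C(OC)OC)[C@H]1OC(=O)C(C)=C1
F5 | step 2 | C8 epimer of ester 6 | CC(C)(C)OC(=O)C[C@@H](C(OC)OC)[C@H]1OC(=O)C(C)=C1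
F6 | step 11 | lactol from reduction of the lactone carbonyl of 11 (anomeric mixture) | CC(C)(C)OC(=O)C(=C)[C@@H](C(OC)OC)[C@@H]1OC(O)[C@@](C)(O[Si](C)(C)C)[C@H]1O[Si](C)(C)C(C)(C)C
F7 | step 11 | open-chain propargylic diol (C1 carbinol epimers, free O8–H) | CC(C)(C)OC(=O)C(=C)[C@@H](C(OC)OC)[C@H](O)[C@H](O[Si](C)(C)C(C)(C)C)[C@](C)(O[Si](C)(C)C)C(O)C#C/C(C)=C\I
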